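## Plan

- **Locants:** ring C1 (CMe2), C2 (CHBr), C3 (CH2), C4 (CHCl), C5 (ring alkene carbon), C6 (CHCl bonded to C1); side chain C7 (=CH) and C8 (CH2Br).
- **Enabling feature:** C8 sits on the C6 side of C5=C7 and C6 carries a heteroatom. The atoms O–C6–C5=C7–C8 can therefore be tied into a five-membered butenolide fused to the cyclohexane. Such a ring exists only with this alkene geometry, which the nearly equal C4 and C6 flanks could not impose on an open olefination.
- **Cuts:** C8–Br, C4–Cl and C6–Cl go back to C–O bonds (both chlorides with inversion), and the enediol goes back to the butenolide. The butenolide is cut at C5–C6, C7–C8 and C8–O into a hept-6-ynal and CO. The ynal is cut at C1–C2 (aldol) and C3–C4 (allylation).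
- **Forward order:** the chain grows C4, then C3/C2, then C1/C6. Cyclohexane and lactone close together in one carbonylative [2+2+1] step. The lactone is then reduced open and the C–O bonds are exchanged for halogen: C6 first, C4 second, C8 last.
- **Stereochemistry:** C4 comes from a catalytic asymmetric allylboration. C2 comes from a reagent-controlled 1,3-anti Mukaiyama aldol followed by invertive bromide opening of a β-lactone. C6 comes from the all-equatorial chair of the key step. Each chloride comes from SN2 inversion of an equatorial alcohol, and the alkene geometry comes from the lactone ring.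

Key step: step 9

Assumption: the facial sense of the two chiral controllers (the R phosphoric acid of step 1 and the L-valine-derived oxazaborolidinone of step 4) is assigned by analogy with aryl and alkyl aldehydes; should either prove opposite, its antipode is used and nothing else changes.

## Route

Step 1
Reactants: 1 3-(trimethylsilyl)prop-2-ynal; 2 allylboronic acid pinacol ester
Product: 4 (3R)-1-(trimethylsilyl)hex-5-en-1-yn-3-ol, via homoallyl pinacol borate 3 (not isolated)
Conditions: (R)-3,3'-bis(2,4,6-triisopropylphenyl)-1,1'-binaphthyl-2,2'-diyl hydrogen phosphate (5 mol %), toluene, −30 °C; then H2O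
Reagents that add atoms: none
Why: Chiral-phosphoric-acid-catalysed allylboration passes through a closed six-membered chair in which the acid hydrogen-bonds to a boronate oxygen and leaves one aldehyde face open, which forms C3–C4 and should set C4 as R.

Step 2
Reactants: 4 (3R)-1-(trimethylsilyl)hex-5-en-1-yn-3-ol
Product: 5 (3R)-3-[(tert-butyldimethylsilyl)oxy]-1-(trimethylsilyl)hex-5-en-1-yne
Conditions: TBSCl, imidazole, DMF, 23 °C
Reagents that add atoms: tert-butyldimethylsilyl chloride, CC(C)(C)[Si](C)(C)Cl
Why: Imidazole-promoted silylation of a secondary alcohol, with TBS chosen because it withstands ozone, LiOH, MgBr2 and zerovalent molybdenum and cannot ionise as a propargylic ester would.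

Step 3
Reactants: 5 (3R)-3-[(tert-butyldimethylsilyl)oxy]-1-(trimethylsilyl)hex-5-en-1-yne
Product: 7 (3R)-3-[(tert-butyldimethylsilyl)oxy]-5-(trimethylsilyl)pent-4-ynal, via secondary ozonide 6 (not isolated)
Conditions: O3, CH2Cl2, −78 °C (stopped at the first blue tint); PPh3, −78 → 23 °C
Reagents that add atoms: ozone, [O-][O+]=O
Why: Ozonolysis with neutral reductive work-up, in which the terminal alkene reacts far faster than the silyl-capped alkyne and the base-sensitive β-silyloxy aldehyde is not exposed to base.

Step 4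
Reactants: 7 (3R)-3-[(tert-butyldimethylsilyl)oxy]-5-(trimethylsilyl)pent-4-ynal; 8 1-methoxy-2-methyl-1-(trimethylsilyloxy)prop-1-ene
Product: 9 methyl (3R,5R)-5-[(tert-butyldimethylsilyl)oxy]-3-hydroxy-2,2-dimethyl-7-(trimethylsilyl)hept-6-ynoate
Conditions: N-tosyl-L-valine (1.1 equiv), BH3·THF (1.0 equiv), CH2Cl2, 0 → 23 °C; then 7 and 8, −78 °C; pH 7 phosphate buffer
Reagents that add atoms: none
Why: Oxazaborolidinone-promoted Mukaiyama aldol through an open transition state, in which the boron Lewis acid exposes one aldehyde face and the polar 1,3-anti preference of a β-silyloxy aldehyde points the same way, so that C1–C2 forms and C2 should be set as the R carbinol anti to C4–O.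

Step 5
Reactants: 9 methyl (3R,5R)-5-[(tert-butyldimethylsilyl)oxy]-3-hydroxy-2,2-dimethyl-7-(trimethylsilyl)hept-6-ynoate
Product: 10 (3R,5R)-5-[(tert-butyldimethylsilyl)oxy]-3-hydroxy-2,2-dimethylhept-6-ynoic acid
Conditions: LiOH, THF/MeOH/H2O, 40 °C; then 1 M HCl to pH 3
Reagents that add atoms: lithium hydroxide (hydroxide oxygen), [Li+].[OH-]
Why: Saponification of the hindered methyl ester, during which hydroxide also effects the usual protiodesilylation of the alkynyl SiMe3 group, so that two unmaskings cost one step while the secondary TBS ether and both stereocentres stay intact.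

Step 6
Reactants: 10 (3R,5R)-5-[(tert-butyldimethylsilyl)oxy]-3-hydroxy-2,2-dimethylhept-6-ynoic acid
Product: 11 (4R)-4-{(2R)-2-[(tert-butyldimethylsilyl)oxy]but-3-yn-1-yl}-3,3-dimethyloxetan-2-one
Conditions: PhSO2Cl, pyridine, 0 °C
Reagents that add atoms: none
Why: β-Lactonisation by carboxyl activation (mixed sulfonic anhydride, then acyl substitution by the C2 hydroxyl) is helped by the gem-dimethyl group and breaks no bond at C2, so the R configuration is retained.

Step 7
Reactants: 11 (4R)-4-{(2R)-2-[(tert-butyldimethylsilyl)oxy]but-3-yn-1-yl}-3,3-dimethyloxetan-2-one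
Product: 12 (3S,5R)-3-bromo-5-[(tert-butyldimethylsilyl)oxy]-2,2-dimethylhept-6-ynoic acid
Conditions: MgBr2·OEt2, Et2O, 0 → 23 °C; then 1 M HCl
Reagents that add atoms: magnesium bromide etherate, [Mg+2].[Br-].[Br-].CCOCC
Why: Lewis-acid-assisted alkyl–oxygen cleavage of a β-lactone by bromide is a strain-driven SN2 reaction in which the four-membered ring ties the quaternary carbon back from the backside path, so C2 is inverted to the S bromide, syn to C4–O.

Step 8
Reactants: 12 (3S,5R)-3-bromo-5-[(tert-butyldimethylsilyl)oxy]-2,2-dimethylhept-6-ynoic acid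
Product: 14 (3S,5R)-3-bromo-5-[(tert-butyldimethylsilyl)oxy]-2,2-dimethylhept-6-ynal, via bromo acid chloride 13 (not isolated)
Conditions: Me2C=C(Cl)NMe2, CH2Cl2, 0 °C; then LiAlH(OtBu)3, THF, −78 °C
Reagents that add atoms: 1-chloro-N,N,2-trimethylprop-1-en-1-amine, CC(C)=C(Cl)N(C)C (its chlorine stands in 13 only)
Why: Neutral acid chloride formation with an α-chloroenamine avoids the carboxylate, which could expel bromide by relactonisation or decarboxylative elimination, and the partial reduction of an acid chloride by the bulky hydride stops at the aldehyde at −78 °C.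

Step 9
Reactants: 14 (3S,5R)-3-bromo-5-[(tert-butyldimethylsilyl)oxy]-2,2-dimethylhept-6-ynal; 15 carbon monoxide
Product: 16 (4R,6S,7aR)-6-bromo-4-[(tert-butyldimethylsilyl)oxy]-7,7-dimethyl-5,6,7,7a-tetrahydro-1-benzofuran-2(4H)-one (Br, OTBS and lactone O all cis)
Conditions: Mo(CO)3(DMF)3 (1.2 equiv, freshly made from Mo(CO)6 in DMF), CO (1 atm), THF (high dilution), 23 °C
Reagents that add atoms: none
Why: After loss of DMF, zerovalent molybdenum binds the alkyne and the C=O group side-on and couples them oxidatively to an oxamolybdacyclopentene (Mo–O–C6–C5=C7), which makes C5–C6; CO then migrates into the Mo–C7 bond (C7–C8) and reductive elimination joins C8 to the oxygen. This is the hetero-Pauson–Khand cyclocarbonylation known for alkynyl aldehydes, run in its room-temperature molybdenum form because the hot Ru3(CO)12 variant would endanger the bromide. The cyclohexane closes 6-exo-dig at the alkyne (6-exo-trig at the carbonyl), and the butenolide closes as a five-membered ring by C–O reductive elimination from the six-membered acyl oxametallacycle. C6 is the only new stereocentre: its C–O bond belongs to the flat metallacycle and so must be equatorial on the forming chair, and only the chair that also keeps C2–Br and C4–OTBS equatorial avoids a 1,3-diaxial Br/OTBS contact, which leads to the all-cis 7aR product. The step needs chemoselectivity for the two π systems over the C–Br bond, which the hindered position of the secondary bromide next to quaternary C1 and the low temperature should secure, whereas the alkene geometry needs no selectivity because the metal, and after insertion C8, is held on C7 on the same side as C6. Quaternary C1 rules out enolisation and loss of HBr and helps the chain to fold (gem-dialkyl effect), and the alkyne is kept unsubstituted because a silyl group on C7 would press against the equatorial C4–OTBS (A1,3 strain) and upset the chair on which the C6 selectivity rests.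

Step 10
Reactants: 16 (4R,6S,7aR)-bromo silyloxy butenolide
Product: 17 C6,C8-diol (2S,4R,6R): C2 Br, C4 OTBS and C6 OH all cis, C5=C7H–C8H2OH with C8 cis to C6 (formal descriptor E, because silyloxy-bearing C4 outranks C6)
Conditions: iBu2AlH (excess), CH2Cl2, −78 → 0 °C; aq. potassium sodium tartrate
Reagents that add atoms: none
Why: Exhaustive 1,2-reduction of a butenolide (lactone, lactol, ring-opened enal, allylic alcohol) touches no alkene bond, so the cis relation of C8 and C6 passes to the open diol, and excess hydride with warming keeps no lactol back that could aromatise to a furan.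

Step 11
Reactants: 17 C6,C8-diol (2S,4R,6R)
Product: 18 C8 pivalate, C6 alcohol, C4 TBS ether (2S,4R,6R), C8 cis to C6
Conditions: tBuCOCl, pyridine, CH2Cl2, 0 °C
Reagents that add atoms: pivaloyl chloride, CC(C)(C)C(=O)Cl
Why: Sterically controlled acylation, in which the bulky acyl chloride takes the primary allylic C8 hydroxyl and leaves the secondary C6 hydroxyl beside the C1 methyl groups free, the pivalate also being slow to migrate.

Step 12
Reactants: 18 C8 pivalate, C6 alcohol, C4 TBS ether
Product: 19 C6 axial chloride, C8 pivalate, C4 TBS ether (2S,4R,6S), C8 cis to C6 (Z)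
Conditions: PPh3, (Cl3C)2CO, CH2Cl2, 0 → 40 °C
Reagents that add atoms: hexachloroacetone, ClC(Cl)(Cl)C(=O)C(Cl)(Cl)Cl
Why: Appel-type deoxychlorination in the variant known to give unrearranged allylic chlorides with inversion: C6 has no β-hydrogen so elimination is excluded, the equatorial C6–O bond lies close to the alkene plane so ionisation and SN2' gain little π assistance, and the backside path runs over the C1–C2 ring bond past axial hydrogens only (C4 still carries its equatorial silyl ether), which should give the axial S chloride.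

Step 13
Reactants: 19 C6 axial chloride, C8 pivalate, C4 TBS ether
Product: 20 C4 alcohol, C6 chloride, C8 pivalate (2S,4R,6S, Z)
Conditions: HF·pyridine, pyridine, THF, 0 → 23 °C
Reagents that add atoms: none
Why: Fluoride-driven silyl ether cleavage under buffered, non-basic conditions spares the pivalate, the bromide and the allylic chloride.

Step 14
Reactants: 20 C4 alcohol, C6 chloride, C8 pivalate
Product: 21 C4,C6-dichloride, C8 pivalate (2S,4S,6S, Z)
Conditions: PPh3, (Cl3C)2CO, CH2Cl2, 0 → 23 °C
Reagents that add atoms: hexachloroacetone, ClC(Cl)(Cl)C(=O)C(Cl)(Cl)Cl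
Why: A second Appel-type deoxychlorination with inversion, now at the less hindered C4, whose equatorial C–O bond has no antiperiplanar hydrogen for E2 and little π overlap for SN2', should give the axial S chloride cis to C6–Cl and trans to C2–Br.

Step 15
Reactants: 21 C4,C6-dichloride, C8 pivalate
Product: 22 (Z)-2-[(2S,4S,6S)-2-bromo-4,6-dichloro-1,1-dimethylcyclohex-5-ylidene]ethanol (route locants)
Conditions: iBu2AlH, CH2Cl2, −78 °C; aq. potassium sodium tartrate
Reagents that add atoms: none
Why: Reductive ester cleavage at low temperature gives a weakly nucleophilic aluminium alkoxide and so avoids the basic conditions under which the C8 alkoxide could displace the cis-placed C6 chloride to form a dihydrofuran.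

Step 16
Reactants: 22 C8 allylic alcohol
Product: 23 (2S,3Z,4S,6S)-6-bromo-3-(2-bromoethylidene)-2,4-dichloro-1,1-dimethylcyclohexane (target; 2S,4S,6S in route locants)
Conditions: CBr4, PPh3, CH2Cl2, −20 °C
Reagents that add atoms: carbon tetrabromide, BrC(Br)(Br)Br
Why: The Appel bromination of a primary allylic alcohol is fast at low temperature, proceeds by SN2 at C8 because SN2' at fully substituted C5 is blocked, and comes last so that no chloride source meets the allylic bromide, leaving the alkene geometry and the three stereocentres unchanged.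

## Compound list

1 | 3-(trimethylsilyl)prop-2-ynal | C[Si](C)(C)C#CC=O | starting material
2 | allylboronic acid pinacol ester | C=CCB1OC(C)(C)C(C)(C)O1 | starting material
3 | 2-{[(3R)-1-(trimethylsilyl)hex-5-en-1-yn-3-yl]oxy}-4,4,5,5-tetramethyl-1,3,2-dioxaborolane | C=CC[C@@H](OB1OC(C)(C)C(C)(C)O1)C#C[Si](C)(C)C | intermediate
4 | (3R)-1-(trimethylsilyl)hex-5-en-1-yn-3-ol | C=CC[C@@H](O)C#C[Si](C)(C)C | intermediate
5 | (3R)-3-[(tert-butyldimethylsilyl)oxy]-1-(trimethylsilyl)hex-5-en-1-yne | C=CC[C@@H](O[Si](C)(C)C(C)(C)C)C#C[Si](C)(C)C | intermediate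
6 | 3-{(2R)-2-[(tert-butyldimethylsilyl)oxy]-4-(trimethylsilyl)but-3-yn-1-yl}-1,2,4-trioxolane (both epimers at the trioxolane carbon) | C1OOC(O1)C[C@@H](O[Si](C)(C)C(C)(C)C)C#C[Si](C)(C)C | intermediate
7 | (3R)-3-[(tert-butyldimethylsilyl)oxy]-5-(trimethylsilyl)pent-4-ynal | O=CC[C@@H](O[Si](C)(C)C(C)(C)C)C#C[Si](C)(C)C | intermediate
8 | 1-methoxy-2-methyl-1-(trimethylsilyloxy)prop-1-ene | COC(O[Si](C)(C)C)=C(C)C | starting material
9 | methyl (3R,5R)-5-[(tert-butyldimethylsilyl)oxy]-3-hydroxy-2,2-dimethyl-7-(trimethylsilyl)hept-6-ynoate | COC(=O)C(C)(C)[C@H](O)C[C@@H](O[Si](C)(C)C(C)(C)C)C#C[Si](C)(C)C | intermediate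
10 | (3R,5R)-5-[(tert-butyldimethylsilyl)oxy]-3-hydroxy-2,2-dimethylhept-6-ynoic acid | OC(=O)C(C)(C)[C@H](O)C[C@@H](O[Si](C)(C)C(C)(C)C)C#C | intermediate
11 | (4R)-4-{(2R)-2-[(tert-butyldimethylsilyl)oxy]but-3-yn-1-yl}-3,3-dimethyloxetan-2-one | CC1(C)C(=O)O[C@@H]1C[C@@H](O[Si](C)(C)C(C)(C)C)C#C | intermediate
12 | (3S,5R)-3-bromo-5-[(tert-butyldimethylsilyl)oxy]-2,2-dimethylhept-6-ynoic acid | OC(=O)C(C)(C)[C@@H](Br)C[C@@H](O[Si](C)(C)C(C)(C)C)C#C | intermediate
13 | (3S,5R)-3-bromo-5-[(tert-butyldimethylsilyl)oxy]-2,2-dimethylhept-6-ynoyl chloride | ClC(=O)C(C)(C)[C@@H](Br)C[C@@H](O[Si](C)(C)C(C)(C)C)C#C | intermediate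
14 | (3S,5R)-3-bromo-5-[(tert-butyldimethylsilyl)oxy]-2,2-dimethylhept-6-ynal | O=CC(C)(C)[C@@H](Br)C[C@@H](O[Si](C)(C)C(C)(C)C)C#C | intermediate
15 | carbon monoxide | [C-]#[O+] | starting material
16 | (4R,6S,7aR)-6-bromo-4-[(tert-butyldimethylsilyl)oxy]-7,7-dimethyl-5,6,7,7a-tetrahydro-1-benzofuran-2(4H)-one | CC1(C)[C@@H](Br)C[C@@H](O[Si](C)(C)C(C)(C)C)C2=CC(=O)O[C@@H]12 | intermediate
17 | C6,C8-diol, C4 TBS ether (2S,4R,6R), C8 cis to C6 | CC1(C)[C@@H](Br)C[C@@H](O[Si](C)(C)C(C)(C)C)/C(=C/CO)[C@H]1O | intermediate
18 | C8 pivalate, C6 alcohol, C4 TBS ether (2S,4R,6R), C8 cis to C6 | CC1(C)[C@@H](Br)C[C@@H](O[Si](C)(C)C(C)(C)C)/C(=C/COC(=O)C(C)(C)C)[C@H]1O | intermediate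
19 | C6 chloride, C8 pivalate, C4 TBS ether (2S,4R,6S), C8 cis to C6 | CC1(C)[C@@H](Br)C[C@@H](O[Si](C)(C)C(C)(C)C)/C(=C/COC(=O)C(C)(C)C)[C@@H]1Cl | intermediate
20 | C4 alcohol, C6 chloride, C8 pivalate (2S,4R,6S), C8 cis to C6 | CC1(C)[C@@H](Br)C[C@@H](O)/C(=C/COC(=O)C(C)(C)C)[C@@H]1Cl | intermediate
21 | C4,C6-dichloride, C8 pivalate (2S,4S,6S), C8 cis to C6 | CC1(C)[C@@H](Br)C[C@H](Cl)/C(=C/COC(=O)C(C)(C)C)[C@@H]1Cl | intermediate
22 | C8 allylic alcohol, C4,C6-dichloride (2S,4S,6S), C8 cis to C6 | CC1(C)[C@@H](Br)C[C@H](Cl)/C(=C/CO)[C@@H]1Cl | intermediate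
23 | (2S,3Z,4S,6S)-6-bromo-3-(2-bromoethylidene)-2,4-dichloro-1,1-dimethylcyclohexane | CC1(C)[C@@H](Br)C[C@H](Cl)/C(=C/CBr)[C@@H]1Cl | target

Total step count: 16. Longest linear sequence: 16 steps (1 to 23).

## Steps most likely to fail

**Step 9.**
- **What may go wrong:** The oxidative coupling may not start at the hindered aldehyde. The unsubstituted alkyne may oligomerise on the metal. Zerovalent molybdenum may attack the C–Br bond.
- **Fallback:** Setting out from 14, the same three bonds are made one after another by known reactions while the lactone lock is kept.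
  - Oxidative methoxycarbonylation of the terminal alkyne (PdCl2 cat., CuCl2, NaOAc, CO, MeOH, 23 °C) forms C7–C8. It gives methyl (4R,6S)-6-bromo-4-[(tert-butyldimethylsilyl)oxy]-7,7-dimethyl-8-oxooct-2-ynoate F1.
  - Anti hydroiodination (NaI, AcOH, 70 °C) gives methyl (2Z,4R,6S)-6-bromo-4-[(tert-butyldimethylsilyl)oxy]-3-iodo-7,7-dimethyl-8-oxooct-2-enoate F2, in which iodine and ester are cis.
  - A Nozaki–Hiyama–Kishi cyclisation (CrCl2, NiCl2 cat., DMF) replaces C–I by C5–C6 with retention. It passes through the same all-equatorial chair, and the chromium alkoxide lactonises onto the cis ester. This comes back to the route at 16.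

**Step 12.**
- **What may go wrong:** Displacement at the hindered C6 may stall. Allylic transposition of the incoming chloride to C7 may compete.
- **Fallback:** Setting out from 18, bimolecular inversion is given up in favour of ionisation (Me3SiCl with catalytic BiCl3, CH2Cl2, low temperature).
  - The allyl cation spanning C6–C5–C7 keeps its geometry.
  - The ring stays anchored by the equatorial C2–Br and C4–OTBS groups.
  - Chloride should add along the axial direction, on the face away from the axial C1 methyl.
  - C7 is deactivated by the neighbouring CH2OPiv group.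
  - The same epimer is expected, so the route is rejoined at 19. No compound outside the list is made (F0).

**Step 7.**
- **What may go wrong:** Bromide attack at the secondary carbon beside the quaternary centre may be outrun by ionisation with a hydride shift (ring expansion to a γ-lactone) or by loss of CO2.
- **Fallback:** Setting out from 9, the strained-ring opening is replaced by displacement on an acyclic sulfonate, whose ionisation is disfavoured by the nearby ester.
  - Tf2O and 2,6-lutidine (CH2Cl2, −78 °C) give methyl (3R,5R)-5-[(tert-butyldimethylsilyl)oxy]-2,2-dimethyl-3-[(trifluoromethanesulfonyl)oxy]-7-(trimethylsilyl)hept-6-ynoate F3.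
  - LiBr in DMF gives, with inversion, methyl (3S,5R)-3-bromo-5-[(tert-butyldimethylsilyl)oxy]-2,2-dimethyl-7-(trimethylsilyl)hept-6-ynoate F4.
  - iBu2AlH (CH2Cl2, −78 °C) gives (3S,5R)-3-bromo-5-[(tert-butyldimethylsilyl)oxy]-2,2-dimethyl-7-(trimethylsilyl)hept-6-yn-1-ol F5.
  - Dess–Martin periodinane gives (3S,5R)-3-bromo-5-[(tert-butyldimethylsilyl)oxy]-2,2-dimethyl-7-(trimethylsilyl)hept-6-ynal F6.
  - K2CO3 in MeOH removes the alkynyl silyl group and comes back to the route at 14.

## Further compounds

F1 | step 9 | methyl (4R,6S)-6-bromo-4-[(tert-butyldimethylsilyl)oxy]-7,7-dimethyl-8-oxooct-2-ynoate | O=CC(C)(C)[C@@H](Br)C[C@@H](O[Si](C)(C)C(C)(C)C)C#CC(=O)OC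
F2 | step 9 | methyl (2Z,4R,6S)-6-bromo-4-[(tert-butyldimethylsilyl)oxy]-3-iodo-7,7-dimethyl-8-oxooct-2-enoate | O=CC(C)(C)[C@@H](Br)C[C@@H](O[Si](C)(C)C(C)(C)C)/C(I)=C/C(=O)OC
F0 | step 12 | none | none
F3 | step 7 | methyl (3R,5R)-5-[(tert-butyldimethylsilyl)oxy]-2,2-dimethyl-3-[(trifluoromethanesulfonyl)oxy]-7-(trimethylsilyl)hept-6-ynoate | COC(=O)C(C)(C)[C@H](OS(=O)(=O)C(F)(F)F)C[C@@H](O[Si](C)(C)C(C)(C)C)C#C[Si](C)(C)C
F4 | step 7 | methyl (3S,5R)-3-bromo-5-[(tert-butyldimethylsilyl)oxy]-2,2-dimethyl-7-(trimethylsilyl)hept-6-ynoate | COC(=O)C(C)(C)[C@@H](Br)C[C@@H](O[Si](C)(C)C(C)(C)C)C#C[Si](C)(C)C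
F5 | step 7 | (3S,5R)-3-bromo-5-[(tert-butyldimethylsilyl)oxy]-2,2-dimethyl-7-(trimethylsilyl)hept-6-yn-1-ol | OCC(C)(C)[C@@H](Br)C[C@@H](O[Si](C)(C)C(C)(C)C)C#C[Si](C)(C)C
F6 | step 7 | (3S,5R)-3-bromo-5-[(tert-butyldimethylsilyl)oxy]-2,2-dimethyl-7-(trimethylsilyl)hept-6-ynal | O=CC(C)(C)[C@@H](Br)C[C@@H](O[Si](C)(C)C(C)(C)C)C#C[Si](C)(C)C
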